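The data were computed on assumed constants, and the scatter is random.

If each portion of partner in this flask has time to stop moving before you look, its end can be reckoned from one number read off an earlier run.

| flask | starting material | partner | remark | time |
|---|---|---|---|---|
| south | 0.25 M | 0.30 M (in portions, 2) | run made earlier; portions every 3.0 d |  |
| west | 1 M | 0.30 M (in portions, 2) | run made earlier; portions every 3.0 d |  |
| north | 0.50 M | 0.60 M (in portions, 2) | run made earlier; portions every 3.0 d |  |
| flask | 0.50 M | 0.300 M (in portions, 2) | the portions of partner follow each other after 3.0 d, the first at the start | 15 d |

| run | time / d | starting material / % | product / % |
|---|---|---|---|
| south | 0.625 | 73.8 | 26.6 |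
| south | 1.67 | 59.5 | 40.6 |
| south | 4.00 | 34.7 | 64.0 |
| south | 10.0 | 29.7 | 70.4 |
| west | 0.625 | 87.2 | 14.1 |
| west | 1.67 | 85.6 | 14.0 |
| west | 4.00 | 73.0 | 27.5 |
| west | 10.0 | 71.5 | 28.0 |
| north | 1.04 | 57.0 | 43.3 |
| north | 3.00 | 51.0 | 48.0 |
| north | 6.00 | 22.5 | 77.3 |
| north | 10.0 | 22.3 | 77.6 |

(standard deviation of a reading: 0.5 percentage points)

- why nothing more happens at 15 d, or that something still does (the partner has run out first / it is still moving / all of the starting material has reacted / forward and back rates have come level)
- share of the starting material used up at 15 d
- product at 15 d, in percent of the starting material charged

- what is said of released group includes crystals
- crystals is a solid; its amount is given per volume of the solution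
- steps that have been proposed: starting material + partner <-> product + released group; crystals <-> released group
- the reaction counts as stopped when no species that holds the starting material changes by six tenths of a point or more over the second half of the time

Take the settings in turn. Time comes first: starting material in the north run fell from 51.0% at 3.00 d to 22.5% at 6.00 d, and the next reading lies 0.2 percentage points lower, inside the scatter. The flask has 12.0 d after its last portion, so by hand more time adds nothing. The spacing of portions then drops out of the reckoning too, though the earlier runs share one spacing and cannot test it.

More partner should raise the yield, and the north run, with 0.60 M, reached 77.6% product. More starting material should lower the percentage, and at equal partner it does: south ended at 70.4%, west at 28.0%.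

To size these two settings, take the saturated quotient, the end value of c(product) / (c(starting material) · c(partner)). By the proposed steps it holds steady while crystals keep dissolved released group at one level, which is thermodynamic control. From the north end, my reading is:

Q = 16.4 /M

South, taken as free of crystals, puts that level near:

0.205 M

For the flask, with x the product formed, I solve:

Q · (c(starting material) − x) · (c(partner) − x) = x, so x = 0.243 M, or 48.5%

This x stands above the level, so the quotient applies.

The forecast says forward and back rates have come level, with 48.7% used up and 48.7% product, slightly above my figure. Of the plateaus it says: “So they are equilibria”.

The flask gives forward and back rates have come level, with 48.6% used up and 48.6% product.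

    starting material + partner ⇌ product + released group (K = 3.30, k = 0.180 /M/h)
    crystals ⇌ released group, rate k2*(cs2 - [released group]) while solid is left; crystals form when [released group] > cs2 (solubility = 0.200 M, k = 2.60 /h)

The undoing of product + released group holds this flask back: with it taken away, its conversion goes from 48.6% to 60.0%, and the answer to why it stops changes. With 19% of its partner left at 15.0 d, the flask's own quotient reads 16.5 /M. Carried to a neighbour flask, charged like this one but with 2.0 M of starting material, Q gives 0.290 M product, or 14.5% of that charge. That neighbour ends at 14.5% product, with 3.42% of its partner left.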